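(All runs come from a simulation for an exercise; the scatter is artificial.)

The leftover comes first: ochre's last reading leaves 30.5% of the charge outside target at 5.00 h, while grey's stands at 98.0% at 12.0 h.

| setting | grey | ochre | winter | dusk | noon | summer |
|---|---|---|---|---|---|---|
| substrate | 0.010 M | 0.010 M | 0.010 M | 0.010 M | 0.010 M | 0.010 M |
| free enzyme | 0.14 µM | 0.14 µM | 0.14 µM | 0.14 µM | 0.14 µM | 0.14 µM |
| added ligand | 0.060 µM | 0.090 µM | 0.12 µM | 0.12 µM | 0.12 µM | 0.12 µM |
| temperature | 20 °C | 40 °C | 55 °C |  | 40 °C | 25 °C |
| remark | run made earlier | run made earlier |  | at 25 °C until 80 min, from then on at 55 °C |  |  |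
| time |  |  | 2.5 h | 2.5 h | 2.5 h | 2.5 h |

- grey (time / h: target / %): 0.833: 16.1; 2.50: 44.6; 4.00: 69.8; 6.00: 92.3; 8.00: 96.2; 12.0: 98.0; 15.0: 95.6
- ochre (time / h: target / %): 0.667: 18.4; 1.33: 34.1; 2.00: 46.4; 3.00: 59.3; 4.00: 67.1; 5.00: 69.5

(standard deviation of a reading: 1 percentage point)

1. which flask leads in amount of target, in percent of the substrate charged ("all alike" within 1.5 percentage points) (winter / dusk / noon / summer / all alike)
2. how much target is there at the end, in percent of the substrate charged: winter
3. how much target is there at the end, in percent of the substrate charged: dusk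
4. how much target is there at the end, in percent of the substrate charged: noon
5. how much target is there at the end, in percent of the substrate charged: summer



The new flasks differ from these runs in temperature and added ligand, so I follow one molecule of substrate to a single fork: does working enzyme reach it before the rate has died?

Ochre starts at 0.276 h⁻¹ of the charge, but between 2.00 h and 3.00 h it makes only 0.129 h⁻¹. Grey goes from 0.193 h⁻¹ to 0.168 h⁻¹. Read as exponential falls, these give a life of the rate of 2.85 h in ochre, shorter than grey's 20.2 h. Both are readings, and grey's carries the scatter badly.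

Winter lies 0.750 of that temperature step beyond ochre. Stepping on by the same factors gives a life of 0.656 h and an early rate of 0.360 h⁻¹, and I assume the added ligand changes neither. That life is shorter than 2.5 h. Rate times life gives 23.6% for winter: this is the enzyme budget, the fraction of the charge a flask turns if its rate falls exponentially from its early value, the total turnover number told per charge.

My life for summer is 12.4 h, longer than 2.5 h, so I reckon summer to use part of its budget in that time: 47.8%. For noon, on ochre's life, I reckon 45.9%. Both estimates stand above winter's budget, and I name no leader between the two on these readings.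

The forecast differs: winter leads, with 25%, 23%, 22% and 14% for winter, dusk, noon and summer. “Allowing for losses, winter probably leads narrowly, but this is uncertain.”

The flasks give 7.09%, 22.9%, 50.2% and 46.8% in that order, so noon leads.

    free enzyme → unfolded enzyme (k = 6.19 × 10⁻⁶ s⁻¹, Ea = 256 kJ mol⁻¹)
    substrate + free enzyme → target + free enzyme, rate k2*[substrate]*[free enzyme]/(1 + ([substrate]/Km2) + ([target]/Kp2)) (0.363 mM, 6.70 mM, k = 18500 M⁻¹ s⁻¹, Ea = 16.0 kJ mol⁻¹)
    target ⇌ isomer of the product (K = 5.03, k = 2.33 × 10⁻⁵ s⁻¹, Ea = 113 kJ mol⁻¹, ΔH = 43.0 kJ mol⁻¹)
    free enzyme + added ligand ⇌ idle complex (K = 3.70 × 10⁶ M⁻¹, k = 1700 M⁻¹ s⁻¹, Ea = 40.0 kJ mol⁻¹, ΔH = 2.00 kJ mol⁻¹)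
    free enzyme + target → spent catalyst (k = 0.0105 M⁻¹ s⁻¹, Ea = 73.0 kJ mol⁻¹)
    (constants at 40 °C)

In winter the path from substrate to target had 87% of its turnover behind it by 1.25 h, when free enzyme stood at 9.68% of its charge and unfolded enzyme at 80.0%. After that, with free enzyme falling to 2.00%, target went over to the isomer of the product, from 10.6% to 7.09% of the substrate charged, while the isomer reached 12.7%. Winter turned 19.8% against my budget for it of 23.6%. The neighbour flask, winter with 5.6 × 10⁻⁷ M of free enzyme, gets a budget of 94.5% when I scale by that charge, and it turned 68.5%, with target at 23.0%.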